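Its constants are assumed; no experiment stands behind them.

From the constants, the way consumed starting material divides between the catalysed and the uncatalysed route can be reckoned by hand.

    starting material + target → side product (k1 = 0.143 L mol⁻¹ s⁻¹)
    coupling partner + catalyst intermediate B → free catalyst + second product (k2 = 48.1 L mol⁻¹ s⁻¹)
    starting material + coupling partner → uncatalysed product (k3 = 0.576 L mol⁻¹ s⁻¹)
    second substrate + free catalyst ⇌ catalyst intermediate B (K4 = 140 L mol⁻¹, k4 = 153 L mol⁻¹ s⁻¹)
    starting material + free catalyst ⇌ catalyst intermediate A (K5 = 40 L mol⁻¹, k5 = 5310 L mol⁻¹ s⁻¹)
    coupling partner + catalyst intermediate A → free catalyst + target (k6 = 165 L mol⁻¹ s⁻¹)

all flasks: starting material 10 mM; free catalyst 0.20 mM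
- alpha: second substrate 20.0 mM; coupling partner 15.0 mM; one stirred flow tank at steady state, fed with the mixture as stated, mean residence time 40 s
- delta: second substrate 20.0 mM; coupling partner 15.0 mM (fed, over 32.0 s); a stirred flask in which coupling partner is dosed at a steady rate over 32.0 s without added volume, worked up at 40 s; time 40 s
- epsilon: second substrate 20.0 mM (fed, over 32.0 s); coupling partner 15.0 mM; a stirred flask in which second substrate is dosed at a steady rate over 32.0 s without added volume, worked up at 40 s; time 40 s
- gamma: second substrate 20.0 mM; coupling partner 15.0 mM; a closed flask charged with all of it at once and left for 40 s; time 40 s

- percentages count the starting material that a species holds: one side product counts as two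
- the stated concentrations are those of everything mixed, before any reaction; amounts are the same in each set-up
- the feed brings no volume worth counting
- run time (delta): 40 s

- the set-up with the highest amount of target at the outlet or at the end, in percent of the starting material put in ("none" if the first two lie within 2 percentage points) (alpha / delta / epsilon / gamma / none)
- amount of target at the outlet or at the end, in percent of the starting material put in, alpha
- amount of target at the outlet or at the end, in percent of the starting material put in, delta
- amount of target at the outlet or at the end, in percent of the starting material put in, epsilon
- amount of target at the outlet or at the end, in percent of the starting material put in, gamma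

Catalyst intermediate A falls back at 133 s⁻¹ but, even at the full charge of coupling partner, goes on to target at 2.48 s⁻¹, so it stays balanced with starting material and free catalyst. Target therefore forms in proportion to starting material, coupling partner and free catalyst, while uncatalysed product forms in proportion to the first two. Dividing one rate by the other removes time and both reagents.

At the full charge of coupling partner, catalyst intermediate B leaves with a half-life of 0.382 s, much shorter than 40 s, so it is balanced too, and at gamma's charges 32.4% of the catalyst is reckoned to stand free. This gives gamma the split 0.742, a selectivity factor: the target formed per uncatalysed product formed. At the start of delta, without coupling partner, the split is 0.546; at the start of epsilon, without second substrate, it is 1.64. So epsilon should stand above gamma and delta below it, and delta's coupling partner also arrives late.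

The split does not say how much is consumed. With gamma's split, both routes together act by hand as one second-order step of 1.00 L mol⁻¹ s⁻¹. This reckoning leaves out the coupling partner spent on second product. Gamma then consumes 4.00 mM of starting material, which makes 17.0% target. The flow tank alpha, reckoned the same way with gamma's split, gives 13.7% target.

The forecast named epsilon, with 11.8%, 10.1%, 21.5% and 15.4% for alpha, delta, epsilon and gamma, its alpha and gamma below the hand figures, reasoning that “holding back the second substrate leaves more catalyst free”.

The simulation gives epsilon as best, with 11.9%, 10.2%, 21.8% and 15.5% for alpha, delta, epsilon and gamma.

Gamma has not come to rest at 40.0 s: 62.4% of the starting material and 58.7% of the coupling partner remain, and target stands to uncatalysed product as 0.734. By 400 s, gamma's coupling partner is down to 2.18%, target has reached 26.9% and side product 8.95%, and the ratio reads 0.655.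

For delta's neighbour with 60 mM of coupling partner, gamma's split, rescaled for that whole charge standing in the flask, becomes 1.06. That flask gives 37.2% target and 38.5% uncatalysed product, a ratio of 0.966.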